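**Assumption:** the target is flat and has no stereocentre, so it is achiral and there is no enantiomer to select. The only stereocentres in the route (in 3 and 5) are formed racemic and are erased in step 2.

## Retrosynthetic overview
1. 9 ⇒ 7: both pyrrole-ring bromines go in last. C2–Br comes from the lactam C=O by deoxybromination, and C3–Br from electrophilic bromination of the resulting 2-bromoindole.
2. 7 ⇒ 5: the N1–C2 lactam bond closes by itself once the nitro group is reduced. The spare chlorine is removed in the same pot.
3. 5 ⇒ 1 + 2: the key C3–C3a bond. C3 arrives as the dichloroacetate carbanion, a masked glyoxylate acyl anion (reversed polarity). It replaces the hydrogen on the acceptor carbon ortho to NO2, so two normally electrophilic carbons are joined.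
4. Ring order: ring A (benzene) is bought with both bromines in place. Ring B (pyrrole) is closed in step 2 and aromatised in step 3.

## Route

**Step 1**
Reactants: 1 1,2-dibromo-4-nitrobenzene; 2 ethyl dichloroacetate
Product: 5 ethyl 2-chloro-2-(4,5-dibromo-2-nitrophenyl)acetate (racemic), via sigma-H adduct 3 (not isolated), via potassium nitrobenzylic carbanion 4 (not isolated)
Conditions: KOtBu (3 equiv), DMF, −40 °C, 20 min (1 + 2 added together to the base); then AcOH
Reagents that add atoms: none
Why: Vicarious nucleophilic substitution of hydrogen: deprotonated 2 is a gem-dihalo carbanion, i.e. a masked glyoxylate acyl anion whose normally electrophilic carbon acts as donor, and it adds to the equally electrophilic C–H carbon ortho to NO2 (para is blocked by Br, addition at C–H is faster than displacement of Br, and the other ortho C–H is walled in by NO2 and Br for this tertiary carbanion), after which KOtBu-induced loss of HCl from 3 rearomatises to 4 and protonation gives 5, whose new stereocentre is racemic and is erased in step 2.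

**Step 2**
Reactants: 5 ethyl 2-chloro-2-(4,5-dibromo-2-nitrophenyl)acetate
Product: 7 5,6-dibromoindolin-2-one, via amino ester 6 (not isolated)
Conditions: Zn dust (10 equiv), AcOH, 25 → 90 °C, 3 h
Reagents that add atoms: none
Why: Dissolving-metal reduction with spontaneous lactamisation (reductive cyclisation of a 2-nitrophenylacetate, Baeyer-type oxindole synthesis): Zn/AcOH takes NO2 to NH2 and cleaves the activated benzylic α-chloro ester C–Cl bond, aniline 6 closes 5-exo-trig on the ester, and aryl C–Br bonds survive, as they do in the standard Zn/AcOH reduction of 3,3,5-tribromooxindoles to 5-bromooxindoles.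

**Step 3**
Reactants: 7 5,6-dibromoindolin-2-one
Product: 9 2,3,5,6-tetrabromo-1H-indole, via 2,5,6-tribromo-1H-indole 8 (not isolated)
Conditions: POBr3 (1.5 equiv), imidazole (1.2 equiv), ClCH2CH2Cl, 85 °C, 3 h; cool to 0 °C; NBS (1.05 equiv), 30 min
Reagents that add atoms: phosphorus oxybromide O=P(Br)(Br)Br; N-bromosuccinimide O=C1CCC(=O)N1Br
Why: Lactam activation and deoxybromination followed by electrophilic aromatic substitution: O-phosphorylation of the lactam and bromide addition–elimination give the imidoyl bromide, which tautomerises to aromatic 8, and C3 is then the only strongly nucleophilic position left (C5 and C6 are occupied, C4 and C7 are deactivated), so one equivalent of NBS brominates there.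

## Compound list
1 | 1,2-dibromo-4-nitrobenzene | O=[N+]([O-])c1ccc(Br)c(Br)c1 | starting material
2 | ethyl dichloroacetate | CCOC(=O)C(Cl)Cl | starting material
3 | sigma-H adduct: potassium [3,4-dibromo-6-(1,1-dichloro-2-ethoxy-2-oxoethyl)cyclohexa-2,4-dien-1-ylidene]azinate (racemic) | CCOC(=O)C(Cl)(Cl)C1C=C(Br)C(Br)=CC1=[N+]([O-])[O-].[K+] | intermediate
4 | potassium salt of the carbanion of ethyl 2-chloro-2-(4,5-dibromo-2-nitrophenyl)acetate | [K+].CCOC(=O)[C-](Cl)c1cc(Br)c(Br)cc1[N+](=O)[O-] | intermediate
5 | ethyl 2-chloro-2-(4,5-dibromo-2-nitrophenyl)acetate (racemic) | CCOC(=O)C(Cl)c1cc(Br)c(Br)cc1[N+](=O)[O-] | intermediate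
6 | ethyl 2-(2-amino-4,5-dibromophenyl)acetate | CCOC(=O)Cc1cc(Br)c(Br)cc1N | intermediate
7 | 5,6-dibromoindolin-2-one (5,6-dibromooxindole) | O=C1Cc2cc(Br)c(Br)cc2N1 | intermediate
8 | 2,5,6-tribromo-1H-indole | Brc1cc2cc(Br)c(Br)cc2[nH]1 | intermediate
9 | 2,3,5,6-tetrabromo-1H-indole (achiral) | Brc1cc2[nH]c(Br)c(Br)c2cc1Br | target

## Step count and risks
Total step count: 3. Longest linear sequence: 3.

**Most likely to fail, in order of risk:**

**Step 1.** A tertiary carbanion has to attack ortho to NO2. Displacement of the para bromine, halophilic attack and self-condensation of 2 all compete.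
The fallback sets out from 1 and comes back at 7. It reverses the polarity on the other partner. Fe powder/NH4Cl in aqueous EtOH reduces 1 to 3,4-dibromoaniline F1. Chloroacetyl chloride in hot toluene gives 2-chloro-N-(3,4-dibromophenyl)acetamide F2. An AlCl3 melt at 160–180 °C (Stollé cyclisation) then uses the α-chloroamide as an enolonium equivalent. The ring carbon para to the 3-bromine, which is the less hindered ortho site, attacks it to give 7.

**Step 3.** The electron-poor lactam may be slow to activate, and 8 may decompose or hydrolyse back to 7 before it is brominated.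
The fallback sets out from 7 and comes back at 9. It removes the carbonyl oxygen by reduction instead of exchanging it for bromide. BH3·THF (0 °C to reflux) reduces the lactam to the hemiaminal, which dehydrates to 5,6-dibromo-1H-indole F5. NBS (2.05 equiv) in CH2Cl2 at 0 °C then brominates first C3, giving 3,5,6-tribromo-1H-indole F6, and then C2, giving 9.

**Step 2.** Zinc may stop at the N-hydroxylactam, leave C–Cl partly intact, or nibble at the aryl bromines.
The fallback sets out from 5 and comes back at 9. It keeps the C3 halogen instead of removing it, so no final bromination is needed. SnCl2·2H2O in EtOAc at 50 °C reduces only the nitro group, and lactamisation gives 5,6-dibromo-3-chloroindolin-2-one F3. LiBr in refluxing acetone (Finkelstein exchange at the activated benzylic α-carbonyl position) gives 3,5,6-tribromoindolin-2-one F4. POBr3 in ClCH2CH2Cl at 85 °C, without base, converts the lactam into the imidoyl bromide, which tautomerises directly to 9.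

## Further compounds
F1 | step 1 | 3,4-dibromoaniline | Nc1ccc(Br)c(Br)c1
F2 | step 1 | 2-chloro-N-(3,4-dibromophenyl)acetamide | O=C(CCl)Nc1ccc(Br)c(Br)c1
F3 | step 2 | 5,6-dibromo-3-chloroindolin-2-one (racemic) | O=C1Nc2cc(Br)c(Br)cc2C1Cl
F4 | step 2 | 3,5,6-tribromoindolin-2-one (racemic) | O=C1Nc2cc(Br)c(Br)cc2C1Br
F5 | step 3 | 5,6-dibromo-1H-indole | Brc1cc2cc[nH]c2cc1Br
F6 | step 3 | 3,5,6-tribromo-1H-indole | Brc1c[nH]c2cc(Br)c(Br)cc12
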